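The constants are invented; the result is computed.

Every mole of starting material charged stays on the books, as starting material, open intermediate, target or homo product, with one homo product counted as two.

    partner → second intermediate (k1 = 1.1 × 10⁻⁴ s⁻¹, Ea1 = 95.0 kJ mol⁻¹)
    open intermediate + second intermediate → target (k2 = 0.0014 M⁻¹ s⁻¹, Ea2 = 59.0 kJ mol⁻¹)
    starting material → open intermediate (k3 = 0.0011 s⁻¹, Ea3 = 83.0 kJ mol⁻¹)
    2 open intermediate → homo product (k4 = 0.0013 M⁻¹ s⁻¹, Ea4 = 53.0 kJ mol⁻¹)
    (constants at 5 °C)

the same everywhere: starting material 0.18 M; partner 0.180 M; time 3.0 h
- summer: at −35 °C until 1.5 h, from then on at 5 °C
- dawn: temperature −15 °C
- spring: temperature 5 °C
- autumn: temperature −35 °C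

- percentages count the starting material that a species holds: one homo product counts as two
- two of one species on the left: rate k times its square, two consumed each time
- all constants are for 5 °C and move with temperature by the activation energies

- the flask that comes out highest in amount of target, in percent of the starting material charged, or "all alike" when all lie within 1.5 percentage points (summer / dawn / spring / autumn / all alike)
- target at the end, in percent of the starting material charged, summer
- target at the end, in percent of the starting material charged, dawn
- target at the end, in percent of the starting material charged, spring
- target at the end, in percent of the starting material charged, autumn

Target needs second intermediate, so one quantity is carried here. In spring it is 1.19, the partner count, meaning the lifetimes of partner spent in the flask. The fraction of partner still unturned is e raised to minus that count, here 30.4%.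

The ledger follows the limiting reagent, starting material, through spring, reckoned by hand.

Opening comes first. Starting material counts 11.9 lifetimes, ten times the partner count, so spring leaves <0.001% of it unopened and the books pass to open intermediate.

Thinning comes next. At the full charge, open intermediate halves through step 4 in 0.594 h, which is shorter than the run. Counting step 4 as its one exit and the full charge as open from the start, this reckoning puts spring's open intermediate at 16.5% of the charge at the end.

Capture follows. Second intermediate is taken at half of its final made share over the run, 34.8% of the charge. Step 2, summed over the open intermediate as it thins from the full charge, gives a capture count of 0.970. So 62.1% of that share is caught, and spring's target entry is 21.6%.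

The books close with homo product at 61.9%.

Autumn, held cold, comes next. Step 2 gains a factor of 73 from the coldest flask to the hottest, and scaling by activation energy gives step 1 a factor of 992. Autumn's partner count is therefore 0.00120, a ceiling of 0.120% on its target. Summer's warm stretch counts 0.594, less than spring's, and the same ledger gives summer 11.0%. Dawn gets no figure from this reckoning. Spring's entry stands above summer's entry and autumn's ceiling.

The forecast named spring, with summer 12.2%, dawn 0.3%, spring 24.5% and autumn <0.001%, on the ground that “homo-coupling takes much of the open intermediate”.

The flasks give spring as highest: spring 22.0%, summer 12.0%, dawn 0.300%, autumn 0%. Spring still holds 22.0% of target against 67.2% of homo product at 3.00 h. Spring held to 5.0 h raises the partner count from 1.19 to 1.98, which leaves 13.8% unturned, and that flask reads 14% of partner with 28.0% of target.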